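Answer 3 questions about one flask of solid substrate under held gas.

solid substrate 0.50 M; gas 200 mM (held); time 1.0 min

- the product standing at 1.0 min, as a percentage of the solid substrate charged
- the change that raises the amount of product at 1.0 min, in percent of the solid substrate charged most ("none" if none brings more than 2 percentage points) (midnight / winter / dawn / summer / none)
- amount of product at 1.0 min, in percent of the solid substrate charged, after dawn

- midnight: doubling the transfer coefficient of step 3, all else as stated
- winter: doubling the saturation concentration of gas, all else as stated
- dawn: doubling the solubility in step 2, all else as stated
- summer: doubling the dissolution coefficient of step 2, all else as stated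

- solid substrate is a solid; its amount is given per volume of the solution
- at the start none of reagent is dissolved
- at the start none of the solid substrate is in solution
- run time (flask): 1.0 min

    starting material + reagent ⇌ product + released group (K1 = 0.68, k1 = 0.282 M⁻¹ s⁻¹)
    solid substrate ⇌ starting material, rate k2*(cs2 - [starting material]) while solid is left; crystals form when [starting material] > cs2 (cs2 = 0.33 M, k2 = 0.146 s⁻¹)
    gas ⇌ reagent, rate k3*(csat - [reagent]) (k3 = 1.73 s⁻¹, csat = 200 mM)
    released group → by-product carried off (k4 = 0.256 s⁻¹)

Solid substrate dissolves to starting material, which takes up reagent from the gas and gives product and released group. Follow one released group to its fork: it leaves as by-product carried off at 0.256 s⁻¹, or it returns with product. With product at half the charge, return runs at 0.104 s⁻¹. Call φ the escape chance, the share of released groups that leave rather than return: 71.2 %.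

My own reckoning follows. Take reagent at saturation, since transfer at 1.73 s⁻¹ is far faster than uptake at 0.141 s⁻¹. The pseudo-first-order forward constant is then 0.0564 s⁻¹. Delay the start by the time of pouring the charge in at full dissolving rate, 10.4 s. Multiply the forward constant by φ and the yield comes to 86.4 %. Halving the delay gives 88.9 % after dawn. Doubling the saturation concentration doubles the forward constant, and that picks winter.

The forecast gives 80 %, winter and 86 %, lower than mine on both yields: “the product creeps up against a reverse reaction held back only by the slow loss of released group”.

The flask gives 83.4 %, winter with a gain of 13 percentage points, and 86.8 %.

Strike out the path to by-product carried off, and the flask falls from 83.4 % to 40.3 %, a change that would make the forecast's 80 % wrong. In the flask at 1.00 min, φ has sunk to 59.7 %. Now take the neighbour flask with 2.0 M of solid substrate: at its product level φ is 53.3 %. Hold that, and its starting material of 13.7 %, over 1.0 min: the forward constant then gives 24.7 % of its charge, and that flask reads 27.0 %.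

(The numbers are invented; the rest is arithmetic.)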